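**Retrosynthetic overview**

- The strategy rests on the ring O1–O2–C3–C4–C5–C6. Its only all-carbon bridge, C4–C5, lies between the two peroxide-bearing carbons C3 and C6. Each can carry a vinyl group, so the ring is closed last, at carbon, as C4=C5 (step 12, the only ring formation).
- Acid 21 ⇐ alcohol 19 ⇐ 1,2-dioxane 18 ⇐ 3,6-dihydro-1,2-dioxin 17 ⇐ ring-closing metathesis of the bis-vinyl dialkyl peroxide 16.
- 16 ⇐ peroxy diol 13 (alkyne to vinyl at C3; glycol cleavage and methylenation to vinyl at C6) ⇐ O–C3 bond by SN2, with inversion, of hydroperoxide 3 on propargylic mesylate 12.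
- 3 ⇐ Sharpless epoxide 2 of geranylgeraniol (C6 set by H2O2 opening with inversion). 12 ⇐ Evans syn aldol 8 (sets Cα and the C3 carbinol).

Key step: step 12

Remark: until the O–C3 bond exists, the carboxyl carbon is carried as a TBS-protected CH2OH and the C3 vinyl group as an ethynyl group, because a secondary allylic sulfonate β to an ester would be lost to E1cB elimination, ionisation and SN2′ attack. The hydroperoxide is alkylated before glycol cleavage so that no free α-hydroperoxy aldehyde is handled.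

**Route**

Step 1
Reactants: 1 (2E,6E,10E)-geranylgeraniol
Product: 2 [(2R,3R)-3-methyl-3-[(3E,7E)-4,8,12-trimethyltrideca-3,7,11-trien-1-yl]oxiran-2-yl]methanol
Conditions: Ti(OiPr)4 (cat.), D-(−)-diethyl tartrate (cat.), tBuOOH, 4 Å MS, CH2Cl2, −20 °C
Reagents that add atoms: tert-butyl hydroperoxide, CC(C)(C)OO
Why: Sharpless asymmetric epoxidation is directed by the allylic hydroxyl, so only C2=C3 of the four alkenes should react, and the D-tartrate ligand delivers oxygen to the face that gives the (2R,3R)-epoxide.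

Step 2
Reactants: 2 [(2R,3R)-3-methyl-3-[(3E,7E)-4,8,12-trimethyltrideca-3,7,11-trien-1-yl]oxiran-2-yl]methanol
Product: 3 (2R,3S,6E,10E)-3-hydroperoxy-3,7,11,15-tetramethylhexadeca-6,10,14-triene-1,2-diol
Conditions: anhydrous H2O2 in Et2O (excess), phosphomolybdic acid (cat.), rt
Reagents that add atoms: hydrogen peroxide, OO
Why: Acid-catalysed perhydrolysis of an epoxide: under the mild heteropolyacid the oxirane should open at the tertiary carbon (better able to bear positive charge, remote from CH2OH) by backside attack of H2O2, which sets the future C6 with inversion (3S) and leaves C2 untouched, while the large excess of H2O2 outcompetes the chain alkenes as nucleophiles.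

Step 3
Reactants: 4 (4S)-4-benzyl-3-propanoyl-1,3-oxazolidin-2-one; 5 3-(trimethylsilyl)prop-2-ynal
Product: 8 (4S)-4-benzyl-3-[(2S,3S)-3-hydroxy-2-methyl-5-(trimethylsilyl)pent-4-ynoyl]-1,3-oxazolidin-2-one, via Z-dibutylboron enolate 6 (not isolated), via dibutylboron aldolate 7 (not isolated)
Conditions: Bu2BOTf, iPr2NEt, CH2Cl2, 0 °C; then 5, −78 to 0 °C; pH 7 buffer, MeOH, H2O2
Reagents that add atoms: none
Why: Evans syn aldol: the Z-boron enolate reacts through a closed Zimmerman–Traxler chair in which the benzyl group of the auxiliary shields one enolate face, which sets Cα (2S) and the carbinol carbon (3S, the usual Evans syn geometry, the alkynyl group outranking C2) with the hydroxyl on the face opposite to the one the peroxide oxygen must finally occupy.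

Step 4
Reactants: 8 (4S)-4-benzyl-3-[(2S,3S)-3-hydroxy-2-methyl-5-(trimethylsilyl)pent-4-ynoyl]-1,3-oxazolidin-2-one
Product: 9 (2R,3S)-2-methyl-5-(trimethylsilyl)pent-4-yne-1,3-diol
Conditions: LiBH4, MeOH (1 equiv), THF, 0 °C
Reagents that add atoms: none
Why: Reductive cleavage of the N-acyl oxazolidinone by borohydride takes the exocyclic carbonyl to CH2OH without touching either stereocentre (Cα becomes R only because CH2OH ranks below C3) and returns the auxiliary, and at the alcohol oxidation level no later base can expel a β-leaving group by E1cB.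

Step 5
Reactants: 9 (2R,3S)-2-methyl-5-(trimethylsilyl)pent-4-yne-1,3-diol
Product: 10 (3S,4R)-5-[(tert-butyldimethylsilyl)oxy]-4-methyl-1-(trimethylsilyl)pent-1-yn-3-ol
Conditions: TBSCl (1.05 equiv), imidazole, CH2Cl2, 0 °C
Reagents that add atoms: tert-butyldimethylsilyl chloride, CC(C)(C)[Si](C)(C)Cl
Why: Silyl ether formation should distinguish the primary from the secondary propargylic hydroxyl on steric grounds.

Step 6
Reactants: 10 (3S,4R)-5-[(tert-butyldimethylsilyl)oxy]-4-methyl-1-(trimethylsilyl)pent-1-yn-3-ol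
Product: 11 (3S,4R)-5-[(tert-butyldimethylsilyl)oxy]-4-methylpent-1-yn-3-ol
Conditions: K2CO3, MeOH, rt
Reagents that add atoms: none
Why: Base-catalysed methanolysis (protodesilylation) cleaves the alkynyl C–Si bond selectively over the alkyl silyl ether, so that no silicon electrophile is present when the peroxide anion is generated.

Step 7
Reactants: 11 (3S,4R)-5-[(tert-butyldimethylsilyl)oxy]-4-methylpent-1-yn-3-ol
Product: 12 (3S,4R)-5-[(tert-butyldimethylsilyl)oxy]-4-methylpent-1-yn-3-yl methanesulfonate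
Conditions: MsCl, Et3N, CH2Cl2, −20 °C; used at once
Reagents that add atoms: methanesulfonyl chloride, CS(=O)(=O)Cl
Why: Sulfonylation at oxygen leaves the configuration of C3 unchanged, and a secondary propargylic mesylate, unlike an allylic one, neither ionises nor rearranges readily.

Step 8
Reactants: 3 (2R,3S,6E,10E)-3-hydroperoxy-3,7,11,15-tetramethylhexadeca-6,10,14-triene-1,2-diol; 12 (3S,4R)-5-[(tert-butyldimethylsilyl)oxy]-4-methylpent-1-yn-3-yl methanesulfonate
Product: 13 (2R,3S,6E,10E)-3-{[(3R,4R)-5-[(tert-butyldimethylsilyl)oxy]-4-methylpent-1-yn-3-yl]peroxy}-3,7,11,15-tetramethylhexadeca-6,10,14-triene-1,2-diol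
Conditions: 3 (1.2 equiv), CsOH·H2O (1.1 equiv), DMF, 0 °C; then 12 (1.0 equiv)
Reagents that add atoms: none
Why: Williamson-type O-alkylation of a hydroperoxide: the caesium peroxide (OOH is far more acidic and, through the α-effect, more nucleophilic than the two hydroxyls) should displace the propargylic mesylate by SN2 with inversion at C3, the alkyne accelerating substitution without offering an easy SN2′ or ionisation path (C3 becomes R only because the alkynyl group outranks Cα).

Step 9
Reactants: 13 (2R,3S,6E,10E)-3-{[(3R,4R)-5-[(tert-butyldimethylsilyl)oxy]-4-methylpent-1-yn-3-yl]peroxy}-3,7,11,15-tetramethylhexadeca-6,10,14-triene-1,2-diol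
Product: 14 (2R,3S,6E,10E)-3-{[(3S,4R)-5-[(tert-butyldimethylsilyl)oxy]-4-methylpent-1-en-3-yl]peroxy}-3,7,11,15-tetramethylhexadeca-6,10,14-triene-1,2-diol
Conditions: H2 (1 atm), Lindlar catalyst, quinoline, EtOAc, 0 °C to rt, stopped after 1 equiv H2
Reagents that add atoms: none
Why: Lindlar semi-hydrogenation: the terminal alkyne binds the poisoned palladium far more strongly than the trisubstituted alkenes or the dialkyl peroxide, so uptake of one equivalent of hydrogen should stop at the C3 vinyl group.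

Step 10
Reactants: 14 (2R,3S,6E,10E)-3-{[(3S,4R)-5-[(tert-butyldimethylsilyl)oxy]-4-methylpent-1-en-3-yl]peroxy}-3,7,11,15-tetramethylhexadeca-6,10,14-triene-1,2-diol
Product: 15 (2S,5E,9E)-2-{[(3S,4R)-5-[(tert-butyldimethylsilyl)oxy]-4-methylpent-1-en-3-yl]peroxy}-2,6,10,14-tetramethylpentadeca-5,9,13-trienal
Conditions: NaIO4, THF/pH 7 buffer, 0 °C to rt
Reagents that add atoms: none
Why: Malaprade glycol cleavage removes C1 as formaldehyde and leaves a non-enolisable aldehyde on the quaternary peroxy carbon, a dialkyl peroxide without α-hydrogen on that side that periodate does not attack.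

Step 11
Reactants: 15 (2S,5E,9E)-2-{[(3S,4R)-5-[(tert-butyldimethylsilyl)oxy]-4-methylpent-1-en-3-yl]peroxy}-2,6,10,14-tetramethylpentadeca-5,9,13-trienal
Product: 16 tert-butyldimethyl{[(2R,3S)-2-methyl-3-{[(3S,6E,10E)-3,7,11,15-tetramethylhexadeca-1,6,10,14-tetraen-3-yl]peroxy}pent-4-en-1-yl]oxy}silane
Conditions: Ph3PCH3Br, KHMDS, THF, 0 °C; then 15, −78 to 0 °C
Reagents that add atoms: methyltriphenylphosphonium bromide, C[P+](c1ccccc1)(c1ccccc1)c1ccccc1.[Br-]
Why: Wittig methylenation: at low temperature the ylide should add to the activated, non-enolisable aldehyde faster than it can deprotonate the C3–H next to the peroxide, and the quaternary stereocentre cannot epimerise.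

Step 12
Reactants: 16 tert-butyldimethyl{[(2R,3S)-2-methyl-3-{[(3S,6E,10E)-3,7,11,15-tetramethylhexadeca-1,6,10,14-tetraen-3-yl]peroxy}pent-4-en-1-yl]oxy}silane
Product: 17 tert-butyldimethyl{(2R)-2-[(3S,6S)-6-methyl-6-[(3E,7E)-4,8,12-trimethyltrideca-3,7,11-trien-1-yl]-3,6-dihydro-1,2-dioxin-3-yl]propoxy}silane
Conditions: Grubbs first-generation catalyst (5–10 mol %), CH2Cl2 (5 mM), 40 °C, argon sparge
Reagents that add atoms: none
Why: The ruthenium benzylidene exchanges onto the less hindered C3 vinyl group, the resulting alkylidene adds across the vinyl group on quaternary C6 to a ruthenacyclobutane, and cycloreversion releases the C4=C5 ring alkene and Ru=CH2, which carries the chain with loss of ethene. The closest known reaction type is ring-closing olefin metathesis of allylic dialkyl peroxides to 3,6-dihydro-1,2-dioxins, the peroxide counterpart of diallyl ether to dihydropyran closures. The one ring is closed as a six-membered ring by C=C formation between the ends of a 1,7-diene whose tether already holds O1–O2, and the ring size allows only the cis alkene. No stereocentre is formed; C3, C6 and Cα were fixed in steps 1–3 and 8 and are not touched. The step needs chemoselectivity for the two monosubstituted alkenes over the three trisubstituted chain alkenes, which a first-generation catalyst (unreactive toward trisubstituted alkenes) and initiation at C3 in place of the hindered C6 vinyl group should secure; this also disfavours the cyclopentene that a C6-bound carbene would form with C9=C10. High dilution and removal of ethene should suppress oligomerisation through the C3 vinyl group.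

Step 13
Reactants: 17 tert-butyldimethyl{(2R)-2-[(3S,6S)-6-methyl-6-[(3E,7E)-4,8,12-trimethyltrideca-3,7,11-trien-1-yl]-3,6-dihydro-1,2-dioxin-3-yl]propoxy}silane
Product: 18 tert-butyldimethyl{(2R)-2-[(3S,6S)-6-methyl-6-[(3E,7E)-4,8,12-trimethyltrideca-3,7,11-trien-1-yl]-1,2-dioxan-3-yl]propoxy}silane
Conditions: KO2CN=NCO2K (excess, in portions), AcOH, CH2Cl2/MeOH, 0 °C to rt
Reagents that add atoms: none
Why: Diimide reduction transfers two hydrogens in a concerted syn fashion and does not cleave O–O; the cis-disubstituted ring alkene flanked by two allylic oxygens should react faster than the three trisubstituted chain alkenes when the reagent is added in portions to full conversion of 17, and the acidic medium avoids the Kornblum–DeLaMare opening that amine bases cause in dihydrodioxins with a C3–H.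

Step 14
Reactants: 18 tert-butyldimethyl{(2R)-2-[(3S,6S)-6-methyl-6-[(3E,7E)-4,8,12-trimethyltrideca-3,7,11-trien-1-yl]-1,2-dioxan-3-yl]propoxy}silane
Product: 19 (2R)-2-[(3S,6S)-6-methyl-6-[(3E,7E)-4,8,12-trimethyltrideca-3,7,11-trien-1-yl]-1,2-dioxan-3-yl]propan-1-ol
Conditions: HF·pyridine, pyridine, THF, 0 °C to rt
Reagents that add atoms: none
Why: Fluoride-driven desilylation under buffered, weakly acidic conditions should free the primary alcohol without protonating the trisubstituted alkenes or opening the saturated peroxide ring.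

Step 15
Reactants: 19 (2R)-2-[(3S,6S)-6-methyl-6-[(3E,7E)-4,8,12-trimethyltrideca-3,7,11-trien-1-yl]-1,2-dioxan-3-yl]propan-1-ol
Product: 21 (2S)-2-[(3S,6S)-6-methyl-6-[(3E,7E)-4,8,12-trimethyltrideca-3,7,11-trien-1-yl]-1,2-dioxan-3-yl]propanoic acid, via peroxy aldehyde 20 (not isolated)
Conditions: TEMPO (cat.), PhI(OAc)2 (2.2 equiv), CH2Cl2/MeCN/H2O, rt
Reagents that add atoms: water, O
Why: Oxoammonium-mediated oxidation (TEMPO/PhI(OAc)2) takes the primary alcohol through the aldehyde hydrate to the acid under neutral to weakly acidic conditions, so that Cα should not epimerise (it becomes S only because CO2H outranks C3), the β-peroxy carbonyl meets no base that could open the ring, and the alkenes and O–O bond are not oxidised.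

**Compound list**

1 | (2E,6E,10E)-geranylgeraniol | CC(C)=CCC/C(C)=C/CC/C(C)=C/CC/C(C)=C/CO | starting material
2 | [(2R,3R)-3-methyl-3-[(3E,7E)-4,8,12-trimethyltrideca-3,7,11-trien-1-yl]oxiran-2-yl]methanol | CC(C)=CCC/C(C)=C/CC/C(C)=C/CC[C@@]1(C)O[C@@H]1CO | intermediate
3 | (2R,3S,6E,10E)-3-hydroperoxy-3,7,11,15-tetramethylhexadeca-6,10,14-triene-1,2-diol | CC(C)=CCC/C(C)=C/CC/C(C)=C/CC[C@@](OO)(C)[C@H](O)CO | intermediate
4 | (4S)-4-benzyl-3-propanoyl-1,3-oxazolidin-2-one | CCC(=O)N1[C@@H](Cc2ccccc2)COC1=O | starting material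
5 | 3-(trimethylsilyl)prop-2-ynal | C[Si](C)(C)C#CC=O | starting material
6 | (4S)-4-benzyl-3-[(1Z)-1-[(dibutylboranyl)oxy]prop-1-en-1-yl]-1,3-oxazolidin-2-one (Z-dibutylboron enolate) | C/C=C(\OB(CCCC)CCCC)N1[C@@H](Cc2ccccc2)COC1=O | intermediate
7 | (4S)-4-benzyl-3-[(2S,3S)-3-[(dibutylboranyl)oxy]-2-methyl-5-(trimethylsilyl)pent-4-ynoyl]-1,3-oxazolidin-2-one (dibutylboron aldolate) | C[Si](C)(C)C#C[C@@H](OB(CCCC)CCCC)[C@H](C)C(=O)N1[C@@H](Cc2ccccc2)COC1=O | intermediate
8 | (4S)-4-benzyl-3-[(2S,3S)-3-hydroxy-2-methyl-5-(trimethylsilyl)pent-4-ynoyl]-1,3-oxazolidin-2-one | C[Si](C)(C)C#C[C@@H](O)[C@H](C)C(=O)N1[C@@H](Cc2ccccc2)COC1=O | intermediate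
9 | (2R,3S)-2-methyl-5-(trimethylsilyl)pent-4-yne-1,3-diol | C[Si](C)(C)C#C[C@@H](O)[C@H](C)CO | intermediate
10 | (3S,4R)-5-[(tert-butyldimethylsilyl)oxy]-4-methyl-1-(trimethylsilyl)pent-1-yn-3-ol | C[Si](C)(C)C#C[C@@H](O)[C@H](C)CO[Si](C)(C)C(C)(C)C | intermediate
11 | (3S,4R)-5-[(tert-butyldimethylsilyl)oxy]-4-methylpent-1-yn-3-ol | C#C[C@@H](O)[C@H](C)CO[Si](C)(C)C(C)(C)C | intermediate
12 | (3S,4R)-5-[(tert-butyldimethylsilyl)oxy]-4-methylpent-1-yn-3-yl methanesulfonate | C#C[C@@H](OS(C)(=O)=O)[C@H](C)CO[Si](C)(C)C(C)(C)C | intermediate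
13 | (2R,3S,6E,10E)-3-{[(3R,4R)-5-[(tert-butyldimethylsilyl)oxy]-4-methylpent-1-yn-3-yl]peroxy}-3,7,11,15-tetramethylhexadeca-6,10,14-triene-1,2-diol | CC(C)=CCC/C(C)=C/CC/C(C)=C/CC[C@@](OO[C@@H](C#C)[C@H](C)CO[Si](C)(C)C(C)(C)C)(C)[C@H](O)CO | intermediate
14 | (2R,3S,6E,10E)-3-{[(3S,4R)-5-[(tert-butyldimethylsilyl)oxy]-4-methylpent-1-en-3-yl]peroxy}-3,7,11,15-tetramethylhexadeca-6,10,14-triene-1,2-diol | CC(C)=CCC/C(C)=C/CC/C(C)=C/CC[C@@](OO[C@@H](C=C)[C@H](C)CO[Si](C)(C)C(C)(C)C)(C)[C@H](O)CO | intermediate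
15 | (2S,5E,9E)-2-{[(3S,4R)-5-[(tert-butyldimethylsilyl)oxy]-4-methylpent-1-en-3-yl]peroxy}-2,6,10,14-tetramethylpentadeca-5,9,13-trienal | CC(C)=CCC/C(C)=C/CC/C(C)=C/CC[C@@](OO[C@@H](C=C)[C@H](C)CO[Si](C)(C)C(C)(C)C)(C)C=O | intermediate
16 | tert-butyldimethyl{[(2R,3S)-2-methyl-3-{[(3S,6E,10E)-3,7,11,15-tetramethylhexadeca-1,6,10,14-tetraen-3-yl]peroxy}pent-4-en-1-yl]oxy}silane | CC(C)=CCC/C(C)=C/CC/C(C)=C/CC[C@@](OO[C@@H](C=C)[C@H](C)CO[Si](C)(C)C(C)(C)C)(C)C=C | intermediate
17 | tert-butyldimethyl{(2R)-2-[(3S,6S)-6-methyl-6-[(3E,7E)-4,8,12-trimethyltrideca-3,7,11-trien-1-yl]-3,6-dihydro-1,2-dioxin-3-yl]propoxy}silane | CC(C)=CCC/C(C)=C/CC/C(C)=C/CC[C@@]1(C)C=C[C@@H]([C@H](C)CO[Si](C)(C)C(C)(C)C)OO1 | intermediate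
18 | tert-butyldimethyl{(2R)-2-[(3S,6S)-6-methyl-6-[(3E,7E)-4,8,12-trimethyltrideca-3,7,11-trien-1-yl]-1,2-dioxan-3-yl]propoxy}silane | CC(C)=CCC/C(C)=C/CC/C(C)=C/CC[C@@]1(C)CC[C@@H]([C@H](C)CO[Si](C)(C)C(C)(C)C)OO1 | intermediate
19 | (2R)-2-[(3S,6S)-6-methyl-6-[(3E,7E)-4,8,12-trimethyltrideca-3,7,11-trien-1-yl]-1,2-dioxan-3-yl]propan-1-ol | CC(C)=CCC/C(C)=C/CC/C(C)=C/CC[C@@]1(C)CC[C@@H]([C@H](C)CO)OO1 | intermediate
20 | (2S)-2-[(3S,6S)-6-methyl-6-[(3E,7E)-4,8,12-trimethyltrideca-3,7,11-trien-1-yl]-1,2-dioxan-3-yl]propanal | CC(C)=CCC/C(C)=C/CC/C(C)=C/CC[C@@]1(C)CC[C@@H]([C@H](C)C=O)OO1 | intermediate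
21 | (2S)-2-[(3S,6S)-6-methyl-6-[(3E,7E)-4,8,12-trimethyltrideca-3,7,11-trien-1-yl]-1,2-dioxan-3-yl]propanoic acid | CC(C)=CCC/C(C)=C/CC/C(C)=C/CC[C@@]1(C)CC[C@@H]([C@H](C)C(=O)O)OO1 | target

**Step count and risks**

Total step count: 15. Longest linear sequence: 13 steps (steps 3–15, from 4 and 5).

Steps most likely to fail:

1. Step 8 (peroxide alkylation). Base-triggered C–C fragmentation of the β-hydroxy hydroperoxide salt, E2 loss of the mesylate towards the conjugated enyne, or alkylation at a hydroxyl could outrun the SN2 coupling. The fallback reverses the order in which the two C–O bonds of the peroxide are made. It sets out from mesylate 12 and epoxy alcohol 2. Mesylate 12 is perhydrolysed (aqueous H2O2, KOH, MeOH, 0 °C; the classical SN2 of a sulfonate by HOO− with inversion) to tert-butyl{[(2R,3R)-3-hydroperoxy-2-methylpent-4-yn-1-yl]oxy}dimethylsilane F1. An excess of this hydroperoxide then opens 2 at its tertiary carbon under phosphomolybdic acid catalysis in dry Et2O, again with inversion, and the route is rejoined at 13.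

2. Step 12 (ring-closing metathesis). Ruthenium could load on the C6 vinyl group and close onto C9=C10 (cyclopentene formation with loss of the chain), or closure onto the hindered C6 alkene could be slow enough for oligomerisation through the C3 vinyl group to take over. The fallback caps the C6 alkene so that the metal can only start at C3. It sets out from aldehyde 15, which is olefinated with ethylidenetriphenylphosphorane (Ph3PCH2CH3Br, KHMDS, THF, −78 °C, Z-selective) to tert-butyldimethyl{[(2R,3S)-2-methyl-3-{[(2Z,4S,7E,11E)-4,8,12,16-tetramethylheptadeca-2,7,11,15-tetraen-4-yl]peroxy}pent-4-en-1-yl]oxy}silane F2. Its 1,2-disubstituted C6 alkene cannot take up the catalyst, so metathesis must begin at the C3 vinyl group and expels propene in place of ethene. The route is rejoined at 17.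

3. Step 9 (semi-hydrogenation). Hydrogenolysis of the O–O bond on palladium, or over-reduction of the new vinyl group, could compete. The fallback postpones the alkyne reduction and replaces hydrogenation by hydrometalation. It sets out from 13, whose diol is cleaved with NaIO4 to (2S,5E,9E)-2-{[(3R,4R)-5-[(tert-butyldimethylsilyl)oxy]-4-methylpent-1-yn-3-yl]peroxy}-2,6,10,14-tetramethylpentadeca-5,9,13-trienal F3. Wittig methylenation then gives tert-butyldimethyl{[(2R,3R)-2-methyl-3-{[(3S,6E,10E)-3,7,11,15-tetramethylhexadeca-1,6,10,14-tetraen-3-yl]peroxy}pent-4-yn-1-yl]oxy}silane F4. Hydrozirconation with Cp2Zr(H)Cl (1.1 equiv, THF, rt), which takes terminal alkynes much faster than the hindered vinyl group and is known to tolerate dialkyl peroxides, gives chlorobis(cyclopentadienyl){(1E,3R,4R)-5-[(tert-butyldimethylsilyl)oxy]-4-methyl-3-{[(3S,6E,10E)-3,7,11,15-tetramethylhexadeca-1,6,10,14-tetraen-3-yl]peroxy}pent-1-en-1-yl}zirconium F5. Protonolysis with water rejoins the route at 16.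

Further compounds
F1 | step 8 | tert-butyl{[(2R,3R)-3-hydroperoxy-2-methylpent-4-yn-1-yl]oxy}dimethylsilane | C#C[C@H](OO)[C@H](C)CO[Si](C)(C)C(C)(C)C
F2 | step 12 | tert-butyldimethyl{[(2R,3S)-2-methyl-3-{[(2Z,4S,7E,11E)-4,8,12,16-tetramethylheptadeca-2,7,11,15-tetraen-4-yl]peroxy}pent-4-en-1-yl]oxy}silane | CC(C)=CCC/C(C)=C/CC/C(C)=C/CC[C@@](OO[C@@H](C=C)[C@H](C)CO[Si](C)(C)C(C)(C)C)(C)/C=C\C
F3 | step 9 | (2S,5E,9E)-2-{[(3R,4R)-5-[(tert-butyldimethylsilyl)oxy]-4-methylpent-1-yn-3-yl]peroxy}-2,6,10,14-tetramethylpentadeca-5,9,13-trienal | CC(C)=CCC/C(C)=C/CC/C(C)=C/CC[C@@](OO[C@@H](C#C)[C@H](C)CO[Si](C)(C)C(C)(C)C)(C)C=O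
F4 | step 9 | tert-butyldimethyl{[(2R,3R)-2-methyl-3-{[(3S,6E,10E)-3,7,11,15-tetramethylhexadeca-1,6,10,14-tetraen-3-yl]peroxy}pent-4-yn-1-yl]oxy}silane | CC(C)=CCC/C(C)=C/CC/C(C)=C/CC[C@@](OO[C@@H](C#C)[C@H](C)CO[Si](C)(C)C(C)(C)C)(C)C=C
F5 | step 9 | chlorobis(cyclopentadienyl){(1E,3R,4R)-5-[(tert-butyldimethylsilyl)oxy]-4-methyl-3-{[(3S,6E,10E)-3,7,11,15-tetramethylhexadeca-1,6,10,14-tetraen-3-yl]peroxy}pent-1-en-1-yl}zirconium | CC(C)=CCC/C(C)=C/CC/C(C)=C/CC[C@@](OO[C@@H](/C=C/[Zr](Cl)(C1C=CC=C1)C1C=CC=C1)[C@H](C)CO[Si](C)(C)C(C)(C)C)(C)C=C
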